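The easy step first: see how fast the flask starts, then how long that start lasts.

| flask | starting material | reagent | capture agent | free catalyst | added ligand | remark | time |
|---|---|---|---|---|---|---|---|
| Monday's | 0.10 M | 1.05 equiv | 0.030 M | 1.6 mol% | 2.3 mM | the very flask that is asked about, followed so far |  |
| Saturday's | 0.10 M | 1.05 equiv | 0.030 M | 1.6 mol% | 1.1 mM | run made earlier |  |
| flask | 0.10 M | 1.05 equiv | 0.0300 M | 1.6 mol% | 2.3 mM |  | 12 min |

- Monday's (time / min: product / %): 0.500: 4.4; 1.33: 9.1; 2.50: 12.9; 4.00: 14.7; 6.00: 16.5; 8.00: 15.8; 10.0: 16.5
- Saturday's (time / min: product / %): 0.333: 2.3; 0.667: 5.8; 1.00: 7.8; 1.33: 10.2; 2.00: 12.5; 2.50: 14.7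

(scatter of a reading: 0.5 percentage points)

- autumn: at 12 min add reagent, 50.0 % of the amount charged, then wait 6.0 min
- spring: at 12 min add free catalyst, 100 % of the amount charged, then wait 6.0 min
- midnight: at 12 min take out 90 % of the product then present, then wait 6.0 min
- winter: change nothing and wait 6.0 min more

- product that was removed still counts
- additions bring no volume worth counting

- product, in percent of the starting material first charged, at 12 min
- what to do for the largest gain in product; "none" if nothing gains more than 2 percentage points (autumn / spring / midnight / winter / none)
- product present, with what was taken out counted in, in percent of the starting material first charged, after autumn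
- product present, with what was taken out counted in, in percent of the starting material first charged, after midnight

Monday's flask, the one you are asked about, reaches 4.4 % at 0.500 min, a pace of 0.0880 min⁻¹ as a share of the charge. Set against a catalyst loading of 1.6 mol%, that means one round of the catalyst takes about 0.182 min. This is the first rung of the ladder.

Next come the plateau readings of Monday's flask, which average 16.3 %. If the pace dies away exponentially, the plateau is pace times working life, so the catalyst works for about 1.85 min, ten times a round. Emptying the starting material at the opening pace would take 11.4 min, longer than that life, so the catalyst stops first. Saturday's flask, with half the added ligand, reads 14.7 % at 2.50 min against 12.9 % for Monday's, a small early difference.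

Carry one number: the turnover budget N, the rounds one catalyst makes before it stops, which is the plateau over the loading, 10.2.

At 12 min Monday's flask is 6.49 lives old, so by my reckoning it stands at the plateau, with 0.025 percentage points still to come. Autumn and midnight put back no working catalyst, so I expect nothing from them. A fresh charge in spring, at budget N, should bring 16 points, against a margin of 2 points.

The forecast gives 16.4 % now, 16.5 % after autumn and 16.5 % after midnight, and it chooses spring, saying “Fresh catalyst should therefore restart the reaction”.

The flask gives 16.6 % now, 16.6 % after autumn and 16.7 % after midnight. The best choice is spring, with a gain of 6.4 points.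

    capture agent + catalyst intermediate D → trapped intermediate (k = 7.33 M⁻¹ s⁻¹)
    starting material + free catalyst ⇌ catalyst intermediate A (K = 2.00 M⁻¹, k = 4.28 M⁻¹ s⁻¹)
    reagent + catalyst intermediate B → catalyst intermediate C (k = 11.9 M⁻¹ s⁻¹)
    catalyst intermediate C → catalyst intermediate D (k = 3.37 s⁻¹)
    catalyst intermediate A → catalyst intermediate B (k = 1.14 s⁻¹)
    free catalyst + added ligand ⇌ idle complex (K = 246 M⁻¹, k = 4.61 M⁻¹ s⁻¹)
    catalyst intermediate D ⇌ free catalyst + product (K = 0.187 M, k = 14.0 s⁻¹)

So the second charge made 4.01 rounds per catalyst, fewer than N, and my gain was too high though the choice stands. In the asked flask at 12.0 min, 99.6 % of the catalyst sits as trapped intermediate, and the step to idle complex makes no difference to the product at that time. In the neighbouring flask, capture agent is cut to 0.012 M, a factor of 2.50. At 12.0 min that flask holds 26.6 % of product, or 1.64 times budget N, close to the square root of that factor, 1.58.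

(The data were generated by integration for an exercise; scatter was added.)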